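**Retrosynthetic overview**

1. The target comes from diketone 24 by a final double methyl addition that makes both C(CH3)(OH) centres. 24 comes from 22 by closing the seven-membered ring last, at the bond CMe2–CH(side chain). 22 comes from the two halves 20 and 12 by cross-metathesis in the CH2CH2 link.
2. Feature used: in the seven-membered ring the CMe2 carbon lies between a ring-fusion CH of the cyclopentene and the side-chain CH, and that CH is α to the carbinol carbon. With the carbinol carbon as a ketone, the ring is an α-tert-alkyl ketone (enol carbon plus tertiary cation). Its seven ring atoms are the six ring carbons of (R)-carvone plus the carvone methyl carbon, so carvone's ring is cut between C1 and C2 and closed again, one carbon larger, between C1 and the old methyl carbon.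
3. Right half: (R)-carvone, α'-allylation and ring-closing metathesis (cyclopentene, cis on the temporary cyclohexenone), C1–C2 cleavage to a keto ester, then ester to CMe2OH and methyl ketone to vinyl ketone 12.
4. Left half: (E)-geranylacetone, Shi bis-epoxidation, then a tandem oxa-/carbacyclisation ended by an enol silane gives oxepane and cyclohexanone together (20).
5. Ring order: cyclopentene (step 2), oxepane then cyclohexane (step 12), cycloheptane (step 15).

Key step: step 15

Assumption: (E)-geranylacetone is used as the pure E isomer, and the Shi ketone derived from D-fructose is taken to give the (R,R)-epoxides of trans-trisubstituted alkenes.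

**Route**

Step 1
Reactants: 1 (R)-(−)-carvone
Product: 2 (5R,6S)-2-methyl-5-(prop-1-en-2-yl)-6-(prop-2-en-1-yl)cyclohex-2-en-1-one
Conditions: LDA, THF, −78 °C; allyl bromide, HMPA, −78 → −20 °C
Reagents that add atoms: allyl bromide, C=CCBr
Why: kinetic α'-deprotonation gives the cross-conjugated lithium dienolate, whose SN2 alkylation places the allyl group anti to the neighbouring isopropenyl group; this centre is α to the ketone and is corrected in step 2.

Step 2
Reactants: 2 (5R,6S)-6-allylcarvone
Product: 4 (3aR,7aR)-3,6-dimethyl-1,3a,4,7a-tetrahydro-7H-inden-7-one, via trans-fused enone 3 (not isolated)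
Conditions: second-generation Grubbs catalyst (3 mol %), CH2Cl2, 40 °C; then DBU, rt
Reagents that add atoms: none
Why: ring-closing metathesis of the allyl and isopropenyl groups gives the 1-methylcyclopentene, and DBU then epimerises the ring-fusion carbon α to the ketone to the cis fusion, which should be the more stable one for a cyclopentene whose double bond is next to the ring fusion.

Step 3
Reactants: 4 cis-fused bicyclic enone
Product: 5 (3aR,7aR)-6-hydroxy-3,6-dimethyl-1,3a,4,5,6,7a-hexahydro-7H-inden-7-one
Conditions: LiBH(s-Bu)3, THF, −78 °C; then 2-(phenylsulfonyl)-3-phenyloxaziridine, −78 → 0 °C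
Reagents that add atoms: 2-(phenylsulfonyl)-3-phenyloxaziridine, O=S(=O)(c1ccccc1)N1OC1c1ccccc1
Why: conjugate hydride addition gives the enolate only at the methyl-bearing carbon, and electrophilic hydroxylation with the Davis oxaziridine gives the tertiary α-ketol, whose carbinol configuration does not matter because the centre is destroyed in step 4.

Step 4
Reactants: 5 α-ketol
Product: 6 methyl (1R,2R)-3-methyl-2-(3-oxobutyl)cyclopent-3-ene-1-carboxylate
Conditions: Pb(OAc)4, MeOH/benzene (1:1), 0 °C
Reagents that add atoms: methanol, CO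
Why: oxidative cleavage of the α-ketol in methanol turns the acyl carbon into the methyl ester and the carbinol carbon into the methyl ketone, and it touches neither the two cis stereocentres nor the alkene.

Step 5
Reactants: 6 keto ester
Product: 7 methyl (1R,2R)-3-methyl-2-[2-(2-methyl-1,3-dioxolan-2-yl)ethyl]cyclopent-3-ene-1-carboxylate
Conditions: ethylene glycol, PPTS, benzene, reflux (Dean–Stark)
Reagents that add atoms: ethylene glycol, OCCO
Why: acid-catalysed ketalisation protects the ketone selectively while the ester and its α-stereocentre stay unchanged.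

Step 6
Reactants: 7 ketal ester
Product: 8 2-{(1R,2R)-3-methyl-2-[2-(2-methyl-1,3-dioxolan-2-yl)ethyl]cyclopent-3-en-1-yl}propan-2-ol
Conditions: MeLi (3 equiv), Et2O/THF, −78 → 0 °C
Reagents that add atoms: methyllithium, [Li]C
Why: double addition of methyllithium to the ester gives the tertiary alcohol whose carbon will be the gem-dimethyl ring carbon, and fast addition at low temperature should outrun epimerisation of the α-carbon.

Step 7
Reactants: 8 ketal alcohol
Product: 9 4-[(1R,5R)-5-(2-hydroxypropan-2-yl)-2-methylcyclopent-2-en-1-yl]butan-2-one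
Conditions: PPTS, acetone/H2O (10:1), 50 °C
Reagents that add atoms: water, O
Why: mild acidic hydrolysis of the dioxolane frees the methyl ketone without dehydrating the tertiary alcohol.

Step 8
Reactants: 9 keto alcohol
Product: 12 5-[(1R,5R)-5-(2-hydroxypropan-2-yl)-2-methylcyclopent-2-en-1-yl]pent-1-en-3-one, via Mannich base 10 (not isolated), via methiodide 11 (not isolated)
Conditions: LDA (2.2 equiv), THF, −78 °C; CH2=NMe2 I (Eschenmoser's salt), −78 → 0 °C; then MeI, CH2Cl2, rt; then aq. NaHCO3
Reagents that add atoms: Eschenmoser's salt, C=[N+](C)C.[I-]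
Why: the kinetic enolate forms at the methyl group (the old carvone methyl carbon) and a Mannich reaction followed by quaternisation and elimination gives the vinyl ketone.

Step 9
Reactants: 13 (E)-geranylacetone
Product: 14 (5R,6R,9R)-5,6:9,10-diepoxy-6,10-dimethylundecan-2-one
Conditions: Shi ketone from D-fructose (30 mol %), Oxone (2KHSO5·KHSO4·K2SO4), K2CO3, n-Bu4NHSO4, MeCN/CH2(OMe)2/aq. Na2B4O7 buffer, 0 °C
Reagents that add atoms: potassium peroxymonosulfate, [K+].[O-]S(=O)(=O)OO
Why: Shi epoxidation by the chiral dioxirane attacks both trans-trisubstituted alkenes from the same face, which sets all three epoxide stereocentres under catalyst control.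

Step 10
Reactants: 14 diepoxy ketone
Product: 17 (6R,7R,10R)-6,7:10,11-diepoxy-7,11-dimethyldodec-1-en-3-one, via Mannich base 15 (not isolated), via methiodide 16 (not isolated)
Conditions: LDA, THF, −78 °C; CH2=NMe2 I (Eschenmoser's salt), −78 → 0 °C; then MeI, CH2Cl2, rt; then aq. NaHCO3
Reagents that add atoms: Eschenmoser's salt, C=[N+](C)C.[I-]
Why: the same Mannich methylenation at the methyl group as in step 8 is used, and the two trisubstituted epoxides should survive the cold lithium enolate.

Step 11
Reactants: 17 diepoxy vinyl ketone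
Product: 18 trimethyl{[(4Z,8R,9R,12R)-8,9:12,13-diepoxy-9,13-dimethyltetradeca-1,4-dien-5-yl]oxy}silane
Conditions: CH2=CHMgBr, CuBr·SMe2 (10 mol %), TMSCl, HMPA, THF, −78 °C; Et3N, pentane
Reagents that add atoms: vinylmagnesium bromide, C=C[Mg]Br; chlorotrimethylsilane, C[Si](C)(C)Cl
Why: copper-catalysed conjugate addition of the vinyl group with silyl trapping gives the enol silane on one side of the ketone only and installs the allyl unit needed for step 13.

Step 12
Reactants: 18 diepoxy enol silane
Product: 20 (3R,5aR,6R,9aR)-3-hydroxy-2,2,5a-trimethyl-6-(prop-2-en-1-yl)octahydro-1-benzoxepin-7(2H)-one, via trimethylsilyl ether 19 (not isolated)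
Conditions: TMSOTf (0.3 equiv), 2,6-di-tert-butyl-4-methylpyridine, CH2Cl2, −78 °C; then 1 M HCl, THF, 0 °C
Reagents that add atoms: none
Why: this is a Lewis-acid-promoted tandem oxa-/carbacyclisation of a bis-epoxide ended by an enol silane, in which the silylated terminal epoxide is opened at its tertiary carbon by the inner epoxide oxygen (oxepane) and the resulting epoxonium ion is opened with inversion at its tertiary carbon by the enol silane through a chair (cyclohexanone), so that the epoxide configurations set the carbinol, the ring-fusion CH–O and the quaternary methyl centres while the allyl-bearing carbon α to the ketone takes the equatorial position.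

Step 13
Reactants: 20 bicyclic allyl ketone; 12 vinyl ketone
Product: 21 (2E)-1-[(3R,5aR,6R,9aR)-3-hydroxy-2,2,5a-trimethyl-7-oxodecahydro-1-benzoxepin-6-yl]-6-[(1R,5R)-5-(2-hydroxypropan-2-yl)-2-methylcyclopent-2-en-1-yl]hex-2-en-4-one
Conditions: second-generation Hoveyda–Grubbs catalyst (5 mol %), CH2Cl2, 40 °C
Reagents that add atoms: none
Why: cross-metathesis of a terminal alkene with a vinyl ketone is selective for the (E)-enone and tolerates the free hydroxyl groups, the isolated ketone and the trisubstituted ring alkene.

Step 14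
Reactants: 21 dihydroxy enone
Product: 22 (3R,5aR,6R,9aR)-6-{(2E)-6-[(1R,5R)-5-(2-acetoxypropan-2-yl)-2-methylcyclopent-2-en-1-yl]-4-oxohex-2-en-1-yl}-2,2,5a-trimethyl-7-oxodecahydro-1-benzoxepin-3-yl acetate
Conditions: Ac2O, DMAP, Et3N, CH2Cl2, 35 °C
Reagents that add atoms: acetic anhydride, CC(=O)OC(C)=O
Why: DMAP-catalysed acylation turns the tertiary alcohol into the leaving group for step 15 and at the same time protects the secondary alcohol.

Step 15
Reactants: 22 bis-acetate enone
Product: 24 (3R,5aR,6R,9aR)-2,2,5a-trimethyl-7-oxo-6-{2-[(3aR,5R,8aR)-1,4,4-trimethyl-6-oxo-3,3a,4,5,6,7,8,8a-octahydroazulen-5-yl]ethyl}decahydro-1-benzoxepin-3-yl acetate, via triethylsilyl enol ether 23 (not isolated)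
Conditions: Et3SiH (1.1 equiv), RhCl(PPh3)3 (2 mol %), benzene, 50 °C; then TiCl4 (3 equiv), 2,6-di-tert-butylpyridine, CH2Cl2, −78 → −40 °C; aq. NaHCO3
Reagents that add atoms: none
Why: RhCl(PPh3)3-catalysed 1,4-hydrosilylation turns the enone into the (Z)-triethylsilyl enol ether 23, and TiCl4 then ionises the tertiary acetate to a tertiary carbocation that is captured by the enol ether carbon with loss of the silyl group, which gives the α-tert-alkyl ketone. The closest known reaction type is the Lewis-acid-mediated α-tert-alkylation of silyl enol ethers with tertiary alkyl electrophiles (Reetz alkylation), in its ring-forming form as a cation cyclisation ended by an enol silane. The seven-membered ring closes in a 7-endo-trig sense with respect to the enol ether double bond (both of its carbons become ring atoms), while the cationic carbon sits outside the cyclopentene on the neighbouring ring-fusion carbon. The one new stereocentre, the CH next to the ketone, is controlled by the cis-fused cyclopentene: in a chair-like closure the side chain should take the pseudo-equatorial position cis to the CH2 bond of the adjacent ring-fusion carbon, and because the centre is α to the ketone the same epimer is also the one expected at equilibrium. The step needs attack through the side-chain carbon and not through the other α-carbon (which would give a five-membered ring), secured because hydrosilylation places the enol double bond only on the enone side; it needs the two arms to meet, secured by their cis relation on the cyclopentene from step 2; and it needs ionisation of the tertiary acetate only, secured because the secondary acetate cannot ionise and its inductive effect keeps the tertiary C–O bond of the oxepane intact. The hindered pyridine and the low temperature are there to hold back proton loss from the cation.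

Step 16
Reactants: 24 diketone acetate
Product: 25 (3R,5aR,6R,7S,9aR)-6-{2-[(3aR,5R,6S,8aR)-6-hydroxy-1,4,4,6-tetramethyl-3,3a,4,5,6,7,8,8a-octahydroazulen-5-yl]ethyl}-2,2,5a,7-tetramethyldecahydro-1-benzoxepine-3,7-diol
Conditions: MeLi (10 equiv), THF/Et2O, −78 → 0 °C; aq. NH4Cl
Reagents that add atoms: methyllithium, [Li]C
Why: 1,2-addition of methyllithium to both ketones should occur in each ring from the face away from the pseudo-axial methyl group on the β-carbon and anti to the α side chain (equatorial attack, as on 3,3,5-trimethylcyclohexanone), which places each new hydroxyl cis to the side chain, and the excess reagent also cleaves the acetate.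

**Compound list**

1 | (R)-(−)-carvone | CC1=CC[C@H](CC1=O)C(C)=C | starting material
2 | (5R,6S)-2-methyl-5-(prop-1-en-2-yl)-6-(prop-2-en-1-yl)cyclohex-2-en-1-one (allyl trans to isopropenyl) | C=CC[C@H]1[C@H](C(C)=C)CC=C(C)C1=O | intermediate
3 | (3aR,7aS)-3,6-dimethyl-1,3a,4,7a-tetrahydro-7H-inden-7-one (trans-fused) | CC1=CC[C@H]2[C@H]1CC=C(C)C2=O | intermediate
4 | (3aR,7aR)-3,6-dimethyl-1,3a,4,7a-tetrahydro-7H-inden-7-one (cis-fused) | CC1=CC[C@@H]2[C@H]1CC=C(C)C2=O | intermediate
5 | (3aR,7aR)-6-hydroxy-3,6-dimethyl-1,3a,4,5,6,7a-hexahydro-7H-inden-7-one (both epimers at C6) | CC1=CC[C@@H]2[C@H]1CCC(C)(O)C2=O | intermediate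
6 | methyl (1R,2R)-3-methyl-2-(3-oxobutyl)cyclopent-3-ene-1-carboxylate (cis) | CC1=CC[C@@H](C(=O)OC)[C@H]1CCC(C)=O | intermediate
7 | methyl (1R,2R)-3-methyl-2-[2-(2-methyl-1,3-dioxolan-2-yl)ethyl]cyclopent-3-ene-1-carboxylate | CC1=CC[C@@H](C(=O)OC)[C@H]1CCC1(C)OCCO1 | intermediate
8 | 2-{(1R,2R)-3-methyl-2-[2-(2-methyl-1,3-dioxolan-2-yl)ethyl]cyclopent-3-en-1-yl}propan-2-ol | CC1=CC[C@@H](C(C)(C)O)[C@H]1CCC1(C)OCCO1 | intermediate
9 | 4-[(1R,5R)-5-(2-hydroxypropan-2-yl)-2-methylcyclopent-2-en-1-yl]butan-2-one | CC1=CC[C@@H](C(C)(C)O)[C@H]1CCC(C)=O | intermediate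
10 | Mannich base: 1-(dimethylamino)-5-[(1R,5R)-5-(2-hydroxypropan-2-yl)-2-methylcyclopent-2-en-1-yl]pentan-3-one | CC1=CC[C@@H](C(C)(C)O)[C@H]1CCC(=O)CCN(C)C | intermediate
11 | methiodide of 10 (trimethylammonium iodide) | CC1=CC[C@@H](C(C)(C)O)[C@H]1CCC(=O)CC[N+](C)(C)C.[I-] | intermediate
12 | 5-[(1R,5R)-5-(2-hydroxypropan-2-yl)-2-methylcyclopent-2-en-1-yl]pent-1-en-3-one | CC1=CC[C@@H](C(C)(C)O)[C@H]1CCC(=O)C=C | intermediate
13 | (E)-geranylacetone, (5E)-6,10-dimethylundeca-5,9-dien-2-one | CC(C)=CCC/C(C)=C/CCC(C)=O | starting material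
14 | (5R,6R,9R)-5,6:9,10-diepoxy-6,10-dimethylundecan-2-one | CC(=O)CC[C@H]1O[C@]1(C)CC[C@H]1OC1(C)C | intermediate
15 | Mannich base: (6R,7R,10R)-1-(dimethylamino)-6,7:10,11-diepoxy-7,11-dimethyldodecan-3-one | CN(C)CCC(=O)CC[C@H]1O[C@]1(C)CC[C@H]1OC1(C)C | intermediate
16 | methiodide of 15 (trimethylammonium iodide) | C[N+](C)(C)CCC(=O)CC[C@H]1O[C@]1(C)CC[C@H]1OC1(C)C.[I-] | intermediate
17 | (6R,7R,10R)-6,7:10,11-diepoxy-7,11-dimethyldodec-1-en-3-one | C=CC(=O)CC[C@H]1O[C@]1(C)CC[C@H]1OC1(C)C | intermediate
18 | trimethyl{[(4Z,8R,9R,12R)-8,9:12,13-diepoxy-9,13-dimethyltetradeca-1,4-dien-5-yl]oxy}silane | C=CC/C=C(\O[Si](C)(C)C)CC[C@H]1O[C@]1(C)CC[C@H]1OC1(C)C | intermediate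
19 | (3R,5aR,6R,9aR)-2,2,5a-trimethyl-6-(prop-2-en-1-yl)-3-[(trimethylsilyl)oxy]octahydro-1-benzoxepin-7(2H)-one | C=CC[C@@H]1[C@@]2(C)CC[C@@H](O[Si](C)(C)C)C(C)(C)O[C@@H]2CCC1=O | intermediate
20 | (3R,5aR,6R,9aR)-3-hydroxy-2,2,5a-trimethyl-6-(prop-2-en-1-yl)octahydro-1-benzoxepin-7(2H)-one (trans-fused, allyl equatorial) | C=CC[C@@H]1[C@@]2(C)CC[C@@H](O)C(C)(C)O[C@@H]2CCC1=O | intermediate
21 | (2E)-1-[(3R,5aR,6R,9aR)-3-hydroxy-2,2,5a-trimethyl-7-oxodecahydro-1-benzoxepin-6-yl]-6-[(1R,5R)-5-(2-hydroxypropan-2-yl)-2-methylcyclopent-2-en-1-yl]hex-2-en-4-one | CC1=CC[C@@H](C(C)(C)O)[C@H]1CCC(=O)/C=C/C[C@@H]1[C@@]2(C)CC[C@@H](O)C(C)(C)O[C@@H]2CCC1=O | intermediate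
22 | bis-acetate of 21 (secondary oxepane acetate and tertiary acetate) | CC1=CC[C@@H](C(C)(C)OC(C)=O)[C@H]1CCC(=O)/C=C/C[C@@H]1[C@@]2(C)CC[C@@H](OC(C)=O)C(C)(C)O[C@@H]2CCC1=O | intermediate
23 | (Z)-triethylsilyl enol ether from 1,4-hydrosilylation of 22 | CC1=CC[C@@H](C(C)(C)OC(C)=O)[C@H]1CC/C(O[Si](CC)(CC)CC)=C/CC[C@@H]1[C@@]2(C)CC[C@@H](OC(C)=O)C(C)(C)O[C@@H]2CCC1=O | intermediate
24 | (3R,5aR,6R,9aR)-2,2,5a-trimethyl-7-oxo-6-{2-[(3aR,5R,8aR)-1,4,4-trimethyl-6-oxo-3,3a,4,5,6,7,8,8a-octahydroazulen-5-yl]ethyl}decahydro-1-benzoxepin-3-yl acetate | CC1=CC[C@@H]2[C@H]1CCC(=O)[C@H](CC[C@@H]1[C@@]3(C)CC[C@@H](OC(C)=O)C(C)(C)O[C@@H]3CCC1=O)C2(C)C | intermediate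
25 | (3R,5aR,6R,7S,9aR)-6-{2-[(3aR,5R,6S,8aR)-6-hydroxy-1,4,4,6-tetramethyl-3,3a,4,5,6,7,8,8a-octahydroazulen-5-yl]ethyl}-2,2,5a,7-tetramethyldecahydro-1-benzoxepine-3,7-diol | CC1=CC[C@@H]2[C@H]1CC[C@](C)(O)[C@H](CC[C@@H]1[C@@]3(C)CC[C@@H](O)C(C)(C)O[C@@H]3CC[C@]1(C)O)C2(C)C | target

**Totals**

Total step count: 16. Longest linear sequence: 12 steps (steps 1–8, then 13–16); the left half takes 4 steps (9–12).

**Steps most likely to fail**

1. Step 15. What may go wrong: loss of a proton from the tertiary cation is faster than the slow closure of the seven-membered ring, so the cation is spent as an alkene. Fallback (sets out from 23, comes back at 24): the elimination is made the first stage on purpose. With TMSOTf and 2,6-di-tert-butylpyridine in CH2Cl2 at −78 °C the tertiary acetate of 23 should leave with loss of a methyl proton, since the hindered base favours the less substituted alkene, and give the isopropenyl triethylsilyl enol ether F1. Hg(OTf)2 (1.05 equiv) in MeCN/CH2Cl2 at −20 °C, then aqueous NaCl, should close the ring by mercury-triggered alkene cyclisation: the mercurinium ion of the 1,1-disubstituted alkene is opened at its tertiary carbon by the enol ether carbon, which makes the same bond as step 15 and gives the organomercury chloride F2. In F2 the CH2HgCl group stands where the second methyl group will be, and either configuration at that carbon serves. NaBH4 in aqueous NaOH/THF then replaces mercury by hydrogen and gives 24.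

2. Step 12. What may go wrong: protodesilylation of the labile trimethylsilyl enol ether before it can end the cascade, and opening of the second epoxide at the wrong carbon, both of which stop the sequence at monocyclic ethers. Fallback (sets out from 14, comes back at 20): NaH and diallyl carbonate in THF at reflux acylate the methyl group of 14 and give the allyl β-keto ester F3, whose enol is a stable terminating nucleophile that needs no silyl group. SnCl4 in CH2Cl2 at −78 °C should run the same oxa-/carbacyclisation and give the bicyclic allyl β-keto ester F4. Pd(PPh3)4 (5 mol %) in THF then effects the decarboxylative allylation (Tsuji allylation), which moves the allyl group onto the ring carbon between the ketone and the quaternary carbon and gives 20.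

3. Step 16. What may go wrong: poor facial selectivity in the methyl addition to the seven-membered ketone, together with enolisation of the two α-branched ketones by the basic reagent. Fallback (sets out from 24, comes back at 25): methylene transfer under thermodynamic control replaces the irreversible methyl addition. Trimethylsulfoxonium iodide and NaH in DMSO (Corey–Chaykovsky reaction, in which betaine formation is reversible so the new C–C bond takes the less hindered equatorial position) should give the bis-spiro-epoxide F5. LiAlH4 in THF then opens both oxiranes at the CH2 carbon, which turns each into a methyl carbinol, removes the acetate and gives 25.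

Further compounds
F1 | step 15 | isopropenyl triethylsilyl enol ether: (3R,5aR,6R,9aR)-2,2,5a-trimethyl-6-{(3Z)-6-[(1R,5R)-2-methyl-5-(prop-1-en-2-yl)cyclopent-2-en-1-yl]-4-[(triethylsilyl)oxy]hex-3-en-1-yl}-7-oxodecahydro-1-benzoxepin-3-yl acetate | CC1=CC[C@@H](C(C)=C)[C@H]1CC/C(O[Si](CC)(CC)CC)=C/CC[C@@H]1[C@@]2(C)CC[C@@H](OC(C)=O)C(C)(C)O[C@@H]2CCC1=O
F2 | step 15 | organomercury chloride: 24 with one ring methyl group replaced by CH2HgCl (either configuration at that carbon) | CC1=CC[C@@H]2[C@H]1CCC(=O)[C@H](CC[C@@H]1[C@@]3(C)CC[C@@H](OC(C)=O)C(C)(C)O[C@@H]3CCC1=O)C2(C)C[Hg]Cl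
F3 | step 12 | allyl (6R,7R,10R)-6,7:10,11-diepoxy-7,11-dimethyl-3-oxododecanoate | C=CCOC(=O)CC(=O)CC[C@H]1O[C@]1(C)CC[C@H]1OC1(C)C
F4 | step 12 | allyl (3R,5aR,9aR)-3-hydroxy-2,2,5a-trimethyl-7-oxodecahydro-1-benzoxepine-6-carboxylate (epimers at C6) | C=CCOC(=O)C1[C@@]2(C)CC[C@@H](O)C(C)(C)O[C@@H]2CCC1=O
F5 | step 16 | bis-spiro-epoxide: 24 with both ketone carbons turned into spiro-oxiranes (oxygen on the face of the later hydroxyl groups) | CC1=CC[C@@H]2[C@H]1CC[C@]1(OC1)[C@H](CC[C@@H]1[C@@]3(C)CC[C@@H](OC(C)=O)C(C)(C)O[C@@H]3CC[C@]14OC4)C2(C)C
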